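All runs come from a simulation for substances that don't exist; noise was put on by code.

Write the balance of Z before reaching for any rate constant, since you asked for a quick number on Saturday's flask.

| flask | Z | remark | time |
|---|---|---|---|
| Saturday's | 0.030 M | the very flask that is asked about, followed so far |  |
| flask | 0.030 M |  | 8.0 h |

Saturday's run (percent of the Z charged)

| time / min | D / % | J / % |
|---|---|---|
| 25.0 | 34.8 | 7.2 |
| 50.0 | 35.8 | 19.3 |
| 80.0 | 31.0 | 32.3 |
| 90.0 | 29.2 | 35.7 |

(standard deviation of a reading: 0.3 percentage points)

- share of D in D plus J at 2.0 min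
- share of D in D plus J at 8.0 h
- which of D and J there is more of at 8.0 h

- the numbers in the tables scatter by 0.3 percentage points (one standard deviation)

Call P the part of the charged Z not standing as J. P falls from 80.7% at 50.0 min to 64.3% at 90.0 min, while the reading D/P stays at 0.444 to 0.454. My assumption is that P in Saturday's flask decays by first order, and on these two readings that gives a constant of 0.00568 min⁻¹.

The time P needs to halve at that constant is the drain half-life, 2.03 h, the first-order half-life of the pool. Carried on from 90.0 min, it puts P at 7.02% at 8.0 h. With D at the same fraction of P, my share of D comes to 3.31%.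

Your forecast, reached by its own route, prints 98.7% at 2.0 min, 3.4% at 8.0 h, and J ahead, adding: “Any reversibility of J would raise this slightly”.

Saturday's flask gives 98.5% at 2.0 min and 10.3% at 8.0 h, with J ahead.

    D ⇌ J (K = 9.66, k = 2.56 × 10⁻⁴ s⁻¹)
    Z ⇌ D (K = 1.27, k = 5.06 × 10⁻⁴ s⁻¹)
    J ⇌ G (K = 0.130, k = 0.00168 s⁻¹)

Carried on from 90.0 min, 2.03 h puts P at 27.4% at 4.00 h and 7.02% at 8.0 h. Saturday's flask has 34.9% and 25.3%, and of the latter 9.71% is G. The reckoning with 2.03 h contains no concentration, so it gives the same 7.02% for the neighbour flask charged with 0.0075 M of Z, a quarter of Saturday's charge. That neighbour flask stands at P = 25.3% at 8.0 h, with a share of D of 10.3%.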